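**Strategy**

The route rests on closing the flavanone ring C last by making the C2–C3 bond. In the target C2 is a benzylic carbon bonded to O1 and ring B, and C3 is the methylene beside the C4 ketone on ring A; C2 can therefore travel as the CH2 of a ring B benzyl ether on a ring A phenol and C3 as a diazomethyl ketone carbon. A chiral dirhodium carboxylate converts the diazoketone into a carbenoid that inserts into one enantiotopic benzylic C–H, which closes ring C and sets (2S)-C2 in one operation. The precursor is a 2-(biarylmethoxy)-4-methoxy-6-(triisopropylsilyloxy)phenyl diazomethyl ketone already carrying the benzyl-protected apigenin unit at C3′.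

Key step: step 9

**Assumptions and design notes**

- Assumption: one enantiomer of Rh2(PTTL)4, dirhodium tetrakis[N-phthaloyl-tert-leucinate], is taken to deliver (2S); the sense of induction is to be established by a trial on 12.
- Remark: the C3′–C8″ biaryl axis has no descriptor in the target and is treated as freely rotating; protected intermediates may show rotamers, which does not affect C2.
- The target is (2S): at C2 the priorities are O1 > C1′ > C3 > H. Diazoketone 12 and insertion product 13 map onto it atom by atom: the methoxy group para to the acyl carbon becomes 7-OMe, the silylated oxygen becomes O5, and ring B carries O4′ and the bond to C8 of the flavone.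
- The second ortho oxygen of ring A carries triisopropylsilyl rather than a smaller silyl group. It should not transfer to the lithium enolate formed beside it in step 8, it should survive wet triethylamine, and it screens its own oxygen from the carbenoid in step 9.
- "Tri-O-benzylapigenin-8-yl" below means 5,7-bis(benzyloxy)-2-[4-(benzyloxy)phenyl]-4-oxo-4H-chromen-8-yl.
- Compounds 1, 4 and 8 are taken as commercial.

**Route**

Step 1
Reactants: 1 apigenin
Product: 2 5,7,4′-tri-O-benzylapigenin
Conditions: BnBr (4 equiv), K2CO3, Bu4NI (cat.), DMF, 80 °C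
Reagents that add atoms: benzyl bromide, BrCc1ccccc1
Why: Williamson ether synthesis; excess benzyl bromide with carbonate in warm DMF should alkylate all three phenols including the hydrogen-bonded 5-OH, and O5 must be capped because a free 5-OH would steer the later iodination to C6.

Step 2
Reactants: 2 5,7,4′-tri-O-benzylapigenin
Product: 3 8-iodo-5,7,4′-tri-O-benzylapigenin
Conditions: N-iodosuccinimide (1.05 equiv), CF3CO2H (cat.), CH2Cl2/MeCN, 0 °C to rt, dark
Reagents that add atoms: N-iodosuccinimide, O=C1CCC(=O)N1I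
Why: Electrophilic aromatic substitution; in a 5,7-dialkoxyflavone the iodonium source should attack C8 of ring A, which is para to O5, ortho to O7 and less crowded than C6 between two benzyloxy groups, while the pyrone ring, ring B and the benzyl phenyl rings are much weaker nucleophiles.

Step 3
Reactants: 4 4-(benzyloxy)-3-bromobenzaldehyde
Product: 5 4-(benzyloxy)-3-(4,4,5,5-tetramethyl-1,3,2-dioxaborolan-2-yl)benzaldehyde
Conditions: B2pin2, PdCl2(dppf) (3 mol %), KOAc, 1,4-dioxane, 85 °C
Reagents that add atoms: bis(pinacolato)diboron, CC1(C)OB(OC1(C)C)B1OC(C)(C)C(C)(C)O1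
Why: Miyaura borylation; oxidative addition into the aryl bromide and acetate-assisted transmetalation from the diboron tolerate the aldehyde and the benzyl ether.

Step 4
Reactants: 3 8-iodo-5,7,4′-tri-O-benzylapigenin; 5 4-(benzyloxy)-3-(4,4,5,5-tetramethyl-1,3,2-dioxaborolan-2-yl)benzaldehyde
Product: 6 4-(benzyloxy)-3-(tri-O-benzylapigenin-8-yl)benzaldehyde
Conditions: Pd(OAc)2 (5 mol %), SPhos (10 mol %), K3PO4, toluene/H2O, 90 °C
Reagents that add atoms: none
Why: Suzuki–Miyaura coupling; the bulky electron-rich biarylphosphine suits tri-ortho-substituted biaryls, and placing iodine on the hindered flavone C8 and boron on the partner with a single ortho oxygen is the arrangement less prone to protodeboronation.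

Step 5
Reactants: 6 4-(benzyloxy)-3-(tri-O-benzylapigenin-8-yl)benzaldehyde
Product: 7 [4-(benzyloxy)-3-(tri-O-benzylapigenin-8-yl)phenyl]methanol
Conditions: NaBH4, THF/MeOH, 0 °C
Reagents that add atoms: none
Why: Hydride reduction; NaBH4 at 0 °C reduces the aryl aldehyde much faster than the flavone carbonyl, which is a vinylogous ester, so only the formyl group should react.

Step 6
Reactants: 7 [4-(benzyloxy)-3-(tri-O-benzylapigenin-8-yl)phenyl]methanol; 8 2′,6′-dihydroxy-4′-methoxyacetophenone (1.5 equiv)
Product: 9 1-{2-hydroxy-4-methoxy-6-[4-(benzyloxy)-3-(tri-O-benzylapigenin-8-yl)benzyloxy]phenyl}ethanone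
Conditions: PPh3, DIAD, THF, 0 °C to rt
Reagents that add atoms: none
Why: Mitsunobu etherification; the acidic phenol protonates the betaine and its phenoxide displaces the primary benzylic oxyphosphonium group, the two OH groups of 8 are equivalent, and the reaction should stop at the monoether because the remaining OH of 9 is tied up in a hydrogen bond to the acetyl group.

Step 7
Reactants: 9 1-{2-hydroxy-4-methoxy-6-[4-(benzyloxy)-3-(tri-O-benzylapigenin-8-yl)benzyloxy]phenyl}ethanone
Product: 10 1-{4-methoxy-2-[4-(benzyloxy)-3-(tri-O-benzylapigenin-8-yl)benzyloxy]-6-(triisopropylsilyloxy)phenyl}ethanone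
Conditions: iPr3SiCl, imidazole, DMAP (cat.), DMF, 40 °C
Reagents that add atoms: triisopropylsilyl chloride, CC(C)[Si](Cl)(C(C)C)C(C)C
Why: Silylation of a phenol with a silyl chloride under imidazole/DMAP catalysis; the hindered silyl group is chosen for its stability in step 8 and for shielding this oxygen in step 9.

Step 8
Reactants: 10 1-{4-methoxy-2-[4-(benzyloxy)-3-(tri-O-benzylapigenin-8-yl)benzyloxy]-6-(triisopropylsilyloxy)phenyl}ethanone
Product: 12 2-diazo-1-{4-methoxy-2-[4-(benzyloxy)-3-(tri-O-benzylapigenin-8-yl)benzyloxy]-6-(triisopropylsilyloxy)phenyl}ethanone, via trifluoroacetyl diketone 11 (not isolated)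
Conditions: LiN(SiMe3)2, THF, −78 °C; CF3CO2CH2CF3; dilute HCl wash; then MeSO2N3, Et3N, H2O (1 equiv), MeCN, rt
Reagents that add atoms: methanesulfonyl azide, CS(=O)(=O)N=[N+]=[N-] (the two diazo nitrogens); 2,2,2-trifluoroethyl trifluoroacetate, O=C(OCC(F)(F)F)C(F)(F)F (adds the trifluoroacetyl group of 11 only, which is lost again)
Why: Detrifluoroacetylative diazo transfer, a Regitz-type transfer to an activated ketone; the kinetic lithium enolate of the methyl ketone is C-trifluoroacetylated, the resulting 1,3-diketone takes the diazo group from the sulfonyl azide, and the trifluoroacetyl group leaves as the sulfonyl trifluoroacetamide to give the terminal diazoketone.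

Step 9
Reactants: 12 2-diazo-1-{4-methoxy-2-[4-(benzyloxy)-3-(tri-O-benzylapigenin-8-yl)benzyloxy]-6-(triisopropylsilyloxy)phenyl}ethanone
Product: 13 (2S)-2-[4-(benzyloxy)-3-(tri-O-benzylapigenin-8-yl)phenyl]-7-methoxy-5-(triisopropylsilyloxy)chroman-4-one
Conditions: Rh2(PTTL)4 (2 mol %) of the handedness that delivers the (2S) product, CH2Cl2, 4 Å molecular sieves, 0 °C, slow addition of 12 at high dilution
Reagents that add atoms: none
Why: The dirhodium complex expels N2 from the diazo carbon to give an electrophilic acceptor-only carbenoid at the future C3, which takes one of the two enantiotopic hydrogens of the neighbouring ArO–CH2–Ar′ group in a concerted, asynchronous three-centre insertion with hydride-shift character and so forms C2–C3. The closest known reaction type is the enantioselective intramolecular C–H insertion of 2-alkoxyaryl diazoketones to chromanones under chiral carboxylates of divalent rhodium. Ring C closes as a six-membered ring by 1,6-insertion (carbenoid C3, C4, C4a, C8a, O1, C2); the atom at the five-ring distance is the ether oxygen, so no smaller carbocycle can form. C2 is set by the chiral pocket of the four N-phthaloyl-tert-leucinate ligands, which should let the large ring B substituent point outward in only one of the two diastereomeric transition states, and because the step is neutral and irreversible the configuration is not exposed to ring opening afterwards. The step needs insertion to win over attack of the ether oxygen on the carbenoid (oxonium ylide, then benzyl shift to a 2-benzylbenzofuran-3-one) and over reaction elsewhere. O1 is a weak donor because it is conjugated through ring A with the ketone, the reacting C–H is doubly activated by O1 and the para-benzyloxyphenyl ring, the other ortho oxygen carries a bulky silyl group with no activated C–H in reach, the four remote benzyl ethers cannot reach the carbenoid through a small ring, and slow addition suppresses carbene dimerisation.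

Step 10
Reactants: 13 (2S)-2-[4-(benzyloxy)-3-(tri-O-benzylapigenin-8-yl)phenyl]-7-methoxy-5-(triisopropylsilyloxy)chroman-4-one
Product: 14 (2S)-2-[4-(benzyloxy)-3-(tri-O-benzylapigenin-8-yl)phenyl]-5-hydroxy-7-methoxychroman-4-one
Conditions: HF·pyridine, pyridine/THF, 0 °C to rt
Reagents that add atoms: none
Why: Fluoride-mediated Si–O cleavage; the phenol ortho to the ketone is a good leaving group on silicon, and the weakly acidic medium never generates the 5-phenoxide, so the E1cB ring opening to the chalcone that would erase C2 cannot start.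

Step 11
Reactants: 14 (2S)-2-[4-(benzyloxy)-3-(tri-O-benzylapigenin-8-yl)phenyl]-5-hydroxy-7-methoxychroman-4-one
Product: 15 (2S)-5-hydroxy-2-{4-hydroxy-3-[5,7-dihydroxy-2-(4-hydroxyphenyl)-4-oxo-4H-chromen-8-yl]phenyl}-7-methoxychroman-4-one (the target)
Conditions: H2 (1 atm), 10% Pd/C, THF/MeOH, rt, stopped once debenzylation is complete
Reagents that add atoms: none
Why: Catalytic hydrogenolysis of aryl benzyl ethers; the four O–CH2Ph bonds should cleave under neutral conditions well before the cyclic benzylic C2–O1 bond, the flavone C2″=C3″ double bond or either ketone is touched, so C2 keeps its configuration.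

**Compound list**

1 | apigenin | O=c1cc(-c2ccc(O)cc2)oc2cc(O)cc(O)c12 | starting material
2 | 5,7,4′-tri-O-benzylapigenin | O=c1cc(-c2ccc(OCc3ccccc3)cc2)oc2cc(OCc3ccccc3)cc(OCc3ccccc3)c12 | intermediate
3 | 8-iodo-5,7,4′-tri-O-benzylapigenin | O=c1cc(-c2ccc(OCc3ccccc3)cc2)oc2c(I)c(OCc3ccccc3)cc(OCc3ccccc3)c12 | intermediate
4 | 4-(benzyloxy)-3-bromobenzaldehyde | O=Cc1ccc(OCc2ccccc2)c(Br)c1 | starting material
5 | 4-(benzyloxy)-3-(4,4,5,5-tetramethyl-1,3,2-dioxaborolan-2-yl)benzaldehyde | O=Cc1ccc(OCc2ccccc2)c(B2OC(C)(C)C(C)(C)O2)c1 | intermediate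
6 | 4-(benzyloxy)-3-(tri-O-benzylapigenin-8-yl)benzaldehyde | O=Cc1ccc(OCc2ccccc2)c(-c2c(OCc3ccccc3)cc(OCc3ccccc3)c3c(=O)cc(-c4ccc(OCc5ccccc5)cc4)oc23)c1 | intermediate
7 | [4-(benzyloxy)-3-(tri-O-benzylapigenin-8-yl)phenyl]methanol | OCc1ccc(OCc2ccccc2)c(-c2c(OCc3ccccc3)cc(OCc3ccccc3)c3c(=O)cc(-c4ccc(OCc5ccccc5)cc4)oc23)c1 | intermediate
8 | 2′,6′-dihydroxy-4′-methoxyacetophenone | COc1cc(O)c(C(C)=O)c(O)c1 | starting material
9 | 1-{2-hydroxy-4-methoxy-6-[4-(benzyloxy)-3-(tri-O-benzylapigenin-8-yl)benzyloxy]phenyl}ethanone | COc1cc(O)c(C(C)=O)c(OCc2ccc(OCc3ccccc3)c(-c3c(OCc4ccccc4)cc(OCc4ccccc4)c4c(=O)cc(-c5ccc(OCc6ccccc6)cc5)oc34)c2)c1 | intermediate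
10 | 1-{4-methoxy-2-[4-(benzyloxy)-3-(tri-O-benzylapigenin-8-yl)benzyloxy]-6-(triisopropylsilyloxy)phenyl}ethanone | COc1cc(O[Si](C(C)C)(C(C)C)C(C)C)c(C(C)=O)c(OCc2ccc(OCc3ccccc3)c(-c3c(OCc4ccccc4)cc(OCc4ccccc4)c4c(=O)cc(-c5ccc(OCc6ccccc6)cc5)oc34)c2)c1 | intermediate
11 | 4,4,4-trifluoro-1-{4-methoxy-2-[4-(benzyloxy)-3-(tri-O-benzylapigenin-8-yl)benzyloxy]-6-(triisopropylsilyloxy)phenyl}butane-1,3-dione | COc1cc(O[Si](C(C)C)(C(C)C)C(C)C)c(C(=O)CC(=O)C(F)(F)F)c(OCc2ccc(OCc3ccccc3)c(-c3c(OCc4ccccc4)cc(OCc4ccccc4)c4c(=O)cc(-c5ccc(OCc6ccccc6)cc5)oc34)c2)c1 | intermediate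
12 | 2-diazo-1-{4-methoxy-2-[4-(benzyloxy)-3-(tri-O-benzylapigenin-8-yl)benzyloxy]-6-(triisopropylsilyloxy)phenyl}ethanone | COc1cc(O[Si](C(C)C)(C(C)C)C(C)C)c(C(=O)C=[N+]=[N-])c(OCc2ccc(OCc3ccccc3)c(-c3c(OCc4ccccc4)cc(OCc4ccccc4)c4c(=O)cc(-c5ccc(OCc6ccccc6)cc5)oc34)c2)c1 | intermediate
13 | (2S)-2-[4-(benzyloxy)-3-(tri-O-benzylapigenin-8-yl)phenyl]-7-methoxy-5-(triisopropylsilyloxy)chroman-4-one | COc1cc(O[Si](C(C)C)(C(C)C)C(C)C)c2c(c1)O[C@H](c1ccc(OCc3ccccc3)c(-c3c(OCc4ccccc4)cc(OCc4ccccc4)c4c(=O)cc(-c5ccc(OCc6ccccc6)cc5)oc34)c1)CC2=O | intermediate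
14 | (2S)-2-[4-(benzyloxy)-3-(tri-O-benzylapigenin-8-yl)phenyl]-5-hydroxy-7-methoxychroman-4-one | COc1cc(O)c2c(c1)O[C@H](c1ccc(OCc3ccccc3)c(-c3c(OCc4ccccc4)cc(OCc4ccccc4)c4c(=O)cc(-c5ccc(OCc6ccccc6)cc5)oc34)c1)CC2=O | intermediate
15 | (2S)-5-hydroxy-2-{4-hydroxy-3-[5,7-dihydroxy-2-(4-hydroxyphenyl)-4-oxo-4H-chromen-8-yl]phenyl}-7-methoxychroman-4-one | COc1cc(O)c2c(c1)O[C@H](c1ccc(O)c(-c3c(O)cc(O)c4c(=O)cc(-c5ccc(O)cc5)oc34)c1)CC2=O | target

**Step count**

Total: 11 steps. Longest linear sequence: 10 steps (1 → 2 → 3 → 6 → 7 → 9 → 10 → 12 → 13 → 14 → 15; step 3 is the side branch).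

**Steps most likely to fail, with fallbacks**

Step 9. The carbenoid may be captured by the ether oxygen and pass through an oxonium ylide with benzyl migration, or the catalyst may discriminate poorly between the two enantiotopic hydrogens. The fallback abandons carbenoid chemistry and sets out from aldehyde 6 and acetophenone 8. A Claisen–Schmidt condensation (KOH, EtOH/THF, rt) should give the (E)-2′,6′-dihydroxy-4′-methoxychalcone F1. Oxa-Michael closure (NaOAc, EtOH, reflux) should then give the racemic 5-hydroxyflavanone F2; either hydroxyl gives the same ring. Preparative chromatography on a chiral stationary phase, amylose tris(3,5-dimethylphenylcarbamate), separates F2 into 14 and the (2R)-enantiomer F3. F3 is returned to F2 by base through F1 and resolved again. The fallback rejoins the route at 14.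

Step 8. The silyl group may transfer to the neighbouring lithium enolate, or the enolate may add to the flavone before it is acylated. The fallback avoids the lithium enolate and sets out from 10. Soft enolisation (Me3SiOTf, Et3N, CH2Cl2, 0 °C) should give the trimethylsilyl enol ether F4. N-Bromosuccinimide (THF, −78 °C) should convert it into the bromomethyl ketone F5. N,N′-Ditosylhydrazine with DBU (THF, 0 °C) should then N-alkylate and lose two sulfinate groups to give diazoketone 12, where the fallback rejoins the route.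

Step 4. Transmetalation onto the crowded C8–palladium centre may be slow, so that protodeboronation of 5 and loss of iodine from 3 take over. The fallback reverses the polarity of the coupling and sets out from iodide 3. Miyaura borylation (B2pin2, PdCl2(dppf), KOAc, 1,4-dioxane, 85 °C) should give the flavone 8-boronate F6. This is coupled with bromide 4 under anhydrous conditions (Pd(PPh3)4, CsF, 1,2-dimethoxyethane, 80 °C) to give 6, where the fallback rejoins the route.

**Further compounds**

F1 | step 9 | (E)-1-(2,6-dihydroxy-4-methoxyphenyl)-3-[4-(benzyloxy)-3-(tri-O-benzylapigenin-8-yl)phenyl]prop-2-en-1-one | COc1cc(O)c(C(=O)/C=C/c2ccc(OCc3ccccc3)c(-c3c(OCc4ccccc4)cc(OCc4ccccc4)c4c(=O)cc(-c5ccc(OCc6ccccc6)cc5)oc34)c2)c(O)c1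
F2 | step 9 | racemic 2-[4-(benzyloxy)-3-(tri-O-benzylapigenin-8-yl)phenyl]-5-hydroxy-7-methoxychroman-4-one | COc1cc(O)c2c(c1)OC(c1ccc(OCc3ccccc3)c(-c3c(OCc4ccccc4)cc(OCc4ccccc4)c4c(=O)cc(-c5ccc(OCc6ccccc6)cc5)oc34)c1)CC2=O
F3 | step 9 | (2R)-2-[4-(benzyloxy)-3-(tri-O-benzylapigenin-8-yl)phenyl]-5-hydroxy-7-methoxychroman-4-one | COc1cc(O)c2c(c1)O[C@@H](c1ccc(OCc3ccccc3)c(-c3c(OCc4ccccc4)cc(OCc4ccccc4)c4c(=O)cc(-c5ccc(OCc6ccccc6)cc5)oc34)c1)CC2=O
F4 | step 8 | trimethylsilyl enol ether of 10 | COc1cc(O[Si](C(C)C)(C(C)C)C(C)C)c(C(=C)O[Si](C)(C)C)c(OCc2ccc(OCc3ccccc3)c(-c3c(OCc4ccccc4)cc(OCc4ccccc4)c4c(=O)cc(-c5ccc(OCc6ccccc6)cc5)oc34)c2)c1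
F5 | step 8 | 2-bromo-1-{4-methoxy-2-[4-(benzyloxy)-3-(tri-O-benzylapigenin-8-yl)benzyloxy]-6-(triisopropylsilyloxy)phenyl}ethanone | COc1cc(O[Si](C(C)C)(C(C)C)C(C)C)c(C(=O)CBr)c(OCc2ccc(OCc3ccccc3)c(-c3c(OCc4ccccc4)cc(OCc4ccccc4)c4c(=O)cc(-c5ccc(OCc6ccccc6)cc5)oc34)c2)c1
F6 | step 4 | 5,7-bis(benzyloxy)-2-[4-(benzyloxy)phenyl]-8-(4,4,5,5-tetramethyl-1,3,2-dioxaborolan-2-yl)-4H-chromen-4-one | O=c1cc(-c2ccc(OCc3ccccc3)cc2)oc2c(B3OC(C)(C)C(C)(C)O3)c(OCc3ccccc3)cc(OCc3ccccc3)c12
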